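**Strategy**

The route builds ring C of the lower (catechin) unit last. Its disconnection cuts the C4–C4a bond and the O1–C8a aryl ether bond, so that a palladium/norbornene (Catellani-type) annulation joins an aryl iodide, which already carries the epicatechin unit at the future C8, with a chiral 3-iodo-1-arylpropane-1,2-diol derivative. In one operation the primary iodide alkylates the only free ortho C–H (C4a) and the benzylic oxygen then takes the place of iodine at C8a. The step exploits the adjacent C4a carbon and C8a oxygen on ring A, with the C8 interflavan substituent as the ortho blocking group that this chemistry needs.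

Key step: step 9

Assumption: the lower unit is numbered as a flavan (O1, C2, C3, C4, C4a, C5–C8, C8a) also in its open-chain and aryl precursors, and 5-iodoresorcinol, 3,4-bis(benzyloxy)benzaldehyde and 4-(benzyloxy)benzoyl chloride are taken as purchasable.

**Route**

Step 1
Reactants: 1 (−)-epicatechin
Product: 2 3,5,7,3′,4′-penta-O-benzyl-(−)-epicatechin
Conditions: BnBr (6 equiv), NaH (5.5 equiv), DMF, 0 °C → rt
Reagents that add atoms: benzyl bromide BrCc1ccccc1
Why: Williamson O-benzylation of the four phenols and, with NaH, of the C3 alkoxide; no stereocentre is touched.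

Step 2
Reactants: 2 3,5,7,3′,4′-penta-O-benzyl-(−)-epicatechin
Product: 3 4β-(2-ethoxyethoxy)-3,5,7,3′,4′-penta-O-benzylepicatechin
Conditions: DDQ (2 equiv), 2-ethoxyethanol (5 equiv), CH2Cl2, rt
Reagents that add atoms: 2-ethoxyethanol CCOCCO
Why: DDQ should abstract hydride from C4, which is activated by the 5,7-dioxygenated ring A, and the benzylic cation is trapped by the alcohol trans to the 3-OBn group (oxidative benzylic etherification); the C4 configuration is lost again in step 5.

Step 3
Reactants: 3 4β-(2-ethoxyethoxy)-3,5,7,3′,4′-penta-O-benzylepicatechin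
Product: 4 8-bromo-4β-(2-ethoxyethoxy)-3,5,7,3′,4′-penta-O-benzylepicatechin
Conditions: NBS (1.05 equiv), CH2Cl2, −40 → 0 °C
Reagents that add atoms: N-bromosuccinimide O=C1CCC(=O)N1Br
Why: Electrophilic aromatic bromination should go to C8, the most nucleophilic position of ring A, and the bromine caps this position so that the unit cannot act as a nucleophile towards its own cation in step 5.

Step 4
Reactants: 5 5-iodoresorcinol
Product: 6 1,3-bis(benzyloxy)-5-iodobenzene
Conditions: BnBr (2.4 equiv), K2CO3, DMF, rt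
Reagents that add atoms: benzyl bromide BrCc1ccccc1
Why: Williamson etherification of both phenols.

Step 5
Reactants: 4 8-bromo-4β-(2-ethoxyethoxy)-3,5,7,3′,4′-penta-O-benzylepicatechin; 6 1,3-bis(benzyloxy)-5-iodobenzene (4 equiv)
Product: 7 (2R,3R,4R)-8-bromo-4β-[2,4-bis(benzyloxy)-6-iodophenyl]-3,5,7,3′,4′-penta-O-benzylepicatechin
Conditions: TMSOTf (0.5 equiv), CH2Cl2, −40 → −20 °C
Reagents that add atoms: none
Why: TMSOTf ionises the C4 ether to the ring-A-stabilised benzylic cation, which alkylates 6 (Friedel–Crafts alkylation) para to one benzyloxy group and ortho to iodine; the arene enters anti to the 2-aryl and 3-OBn groups on the α-face, so the new C4 stereocentre should be 4β (3,4-trans) under substrate control.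

Step 6
Reactants: 8 3,4-bis(benzyloxy)benzaldehyde
Product: 9 rac-1-[3,4-bis(benzyloxy)phenyl]prop-2-en-1-ol
Conditions: CH2=CHMgBr, THF, −78 → 0 °C; then H2O
Reagents that add atoms: vinylmagnesium bromide C=C[Mg]Br
Why: Grignard addition to the aldehyde; the racemate is resolved in step 7.

Step 7
Reactants: 9 rac-1-[3,4-bis(benzyloxy)phenyl]prop-2-en-1-ol
Product: 10 (R)-[3,4-bis(benzyloxy)phenyl][(S)-oxiran-2-yl]methanol
Conditions: Ti(OiPr)4 (0.2 equiv), D-(−)-diisopropyl tartrate (0.24 equiv), t-BuOOH (0.6 equiv), 4 Å MS, CH2Cl2, −20 °C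
Reagents that add atoms: tert-butyl hydroperoxide CC(C)(C)OO
Why: Sharpless kinetic resolution: with the D-tartrate the (S)-alcohol should be epoxidised much faster than the (R)-alcohol and with erythro selectivity, so reagent control sets the carbinol (R) and oxirane (S) centres; unreacted (R)-9 is removed by chromatography.

Step 8
Reactants: 10 (R)-[3,4-bis(benzyloxy)phenyl][(S)-oxiran-2-yl]methanol
Product: 13 (1R,2R)-1-[3,4-bis(benzyloxy)phenyl]-2-[(tert-butyldimethylsilyl)oxy]-3-iodopropan-1-ol, via O-trimethylsilyl epoxide 11 (not isolated), via O-trimethylsilyl O-TBS iodide 12 (not isolated)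
Conditions: N,O-bis(trimethylsilyl)acetamide (1.2 equiv), MeCN, rt; then TBSCl (1.3 equiv), NaI (1.5 equiv), −20 °C; then citric acid, MeOH, 0 °C
Reagents that add atoms: tert-butyldimethylsilyl chloride CC(C)(C)[Si](C)(C)Cl; sodium iodide [Na+].[I-]
Why: Transient O-silylation protects the carbinol, the silyl iodide made in situ opens the terminal epoxide at CH2 (silyl iodide epoxide opening) to put iodine on C4 and TBS on the C3 oxygen without touching a stereocentre, and mild acidic methanolysis should remove only the TMS group.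

Step 9
Reactants: 7 (2R,3R,4R)-8-bromo-4β-[2,4-bis(benzyloxy)-6-iodophenyl]-3,5,7,3′,4′-penta-O-benzylepicatechin; 13 (1R,2R)-1-[3,4-bis(benzyloxy)phenyl]-2-[(tert-butyldimethylsilyl)oxy]-3-iodopropan-1-ol (2.5 equiv)
Product: 14 benzyl-protected 8-bromo (4β→8) dimer, 3-O-(tert-butyldimethylsilyl) on the lower unit
Conditions: Pd(OAc)2 (10 mol %), RuPhos (20 mol %), norbornene (1 equiv), Cs2CO3 (3 equiv), 1,4-dioxane, 100 °C
Reagents that add atoms: none
Why: Proposed new method: zerovalent palladium should insert into the C8a–I bond of 7, and norbornene carbopalladation followed by base-assisted palladation of the only free ortho C–H (C4a) gives the aryl–norbornyl palladacycle of divalent palladium; this is alkylated by the primary iodide of 13 (SN2-type oxidative addition to tetravalent palladium, then C–C reductive elimination) to form C4–C4a, norbornene is extruded, and the arylpalladium at C8a is captured by the benzylic alkoxide with C–O reductive elimination forming O1–C8a. The closest known reaction type is the palladium/norbornene (Catellani) annulation of aryl iodides with epoxides to 2,3-dihydrobenzofurans and with bromoalkylamines to tetrahydroquinolines, together with intramolecular palladium-catalysed aryl etherification to chromans; the alkylation–etherification sequence with a γ-hydroxy alkyl iodide to a six-membered ring has not been shown. Ring C is closed by C(aryl)–O reductive elimination from a seven-membered oxapalladacycle, a formal [3+3] annulation onto C4a and C8a. No stereocentre is formed: C2 and C3 of the lower unit come from 13 with retention because none of their bonds is touched, and the three centres of the upper unit are spectators. The step needs site selectivity (the C8 flavanyl group blocks the second ortho position and drives norbornene extrusion), ring-size selectivity (the TBS ether on the C3 oxygen leaves only the benzylic oxygen free to close) and chemoselectivity for C–I over the C8–Br cap (iodide is the faster partner, and reduction of that bromide would be harmless because it is removed in step 12).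

Step 10
Reactants: 14 benzyl-protected 8-bromo (4β→8) dimer, 3-O-(tert-butyldimethylsilyl) on the lower unit
Product: 15 benzyl-protected 8-bromo (4β→8) dimer
Conditions: HF·pyridine, pyridine, THF, 0 °C → rt
Reagents that add atoms: none
Why: Fluoride cleaves the Si–O bond of the TBS ether (desilylation), while benzyl ethers, the aryl bromide and the interflavan bond should be inert.

Step 11
Reactants: 15 benzyl-protected 8-bromo (4β→8) dimer; 16 4-(benzyloxy)benzoyl chloride
Product: 17 benzyl-protected 8-bromo derivative of the target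
Conditions: Et3N, DMAP (cat.), CH2Cl2, rt
Reagents that add atoms: none
Why: DMAP-catalysed acylation of the only free hydroxyl, the C3–OH of the lower unit, with retention at C3.

Step 12
Reactants: 17 benzyl-protected 8-bromo derivative of the target
Product: 18 the target
Conditions: H2 (1 atm), Pd(OH)2/C, Et3N (1.1 equiv), THF/MeOH, rt
Reagents that add atoms: none
Why: Hydrogenolysis over Pd(OH)2/C should remove all ten benzyl ethers and the C8 bromine, while the benzoate ester, the interflavan bond and all stereocentres stay untouched.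

**Compound list**

1 | (−)-epicatechin, (2R,3R)-2-(3,4-dihydroxyphenyl)chromane-3,5,7-triol | O[C@@H]1Cc2c(O)cc(O)cc2O[C@@H]1c1ccc(O)c(O)c1 | starting material
2 | 3,5,7,3′,4′-penta-O-benzyl-(−)-epicatechin | c3ccccc3CO[C@@H]1Cc2c(OCc3ccccc3)cc(OCc3ccccc3)cc2O[C@@H]1c8ccc(OCc3ccccc3)c(OCc3ccccc3)c8 | intermediate
3 | 4β-(2-ethoxyethoxy)-3,5,7,3′,4′-penta-O-benzylepicatechin (2,3-cis-3,4-trans) | c3ccccc3CO[C@@H]1[C@@H](OCCOCC)c2c(OCc3ccccc3)cc(OCc3ccccc3)cc2O[C@@H]1c8ccc(OCc3ccccc3)c(OCc3ccccc3)c8 | intermediate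
4 | 8-bromo-4β-(2-ethoxyethoxy)-3,5,7,3′,4′-penta-O-benzylepicatechin | c3ccccc3CO[C@@H]1[C@@H](OCCOCC)c2c(OCc3ccccc3)cc(OCc3ccccc3)c(Br)c2O[C@@H]1c8ccc(OCc3ccccc3)c(OCc3ccccc3)c8 | intermediate
5 | 5-iodoresorcinol (5-iodobenzene-1,3-diol) | Oc1cc(O)cc(I)c1 | starting material
6 | 1,3-bis(benzyloxy)-5-iodobenzene | Ic1cc(OCc2ccccc2)cc(OCc2ccccc2)c1 | intermediate
7 | (2R,3R,4R)-8-bromo-4β-[2,4-bis(benzyloxy)-6-iodophenyl]-3,5,7,3′,4′-penta-O-benzylepicatechin (2,3-cis-3,4-trans) | c3ccccc3CO[C@@H]1[C@@H](c4c(I)cc(OCc3ccccc3)cc4OCc3ccccc3)c2c(OCc3ccccc3)cc(OCc3ccccc3)c(Br)c2O[C@@H]1c8ccc(OCc3ccccc3)c(OCc3ccccc3)c8 | intermediate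
8 | 3,4-bis(benzyloxy)benzaldehyde | O=Cc1ccc(OCc2ccccc2)c(OCc2ccccc2)c1 | starting material
9 | rac-1-[3,4-bis(benzyloxy)phenyl]prop-2-en-1-ol | C=CC(O)c1ccc(OCc2ccccc2)c(OCc2ccccc2)c1 | intermediate
10 | (R)-[3,4-bis(benzyloxy)phenyl][(S)-oxiran-2-yl]methanol (erythro) | O[C@@H]([C@@H]1CO1)c1ccc(OCc2ccccc2)c(OCc2ccccc2)c1 | intermediate
11 | {(R)-[3,4-bis(benzyloxy)phenyl][(S)-oxiran-2-yl]methoxy}trimethylsilane | C[Si](C)(C)O[C@@H]([C@@H]1CO1)c1ccc(OCc2ccccc2)c(OCc2ccccc2)c1 | intermediate (not isolated)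
12 | (1R,2R)-1-[3,4-bis(benzyloxy)phenyl]-2-[(tert-butyldimethylsilyl)oxy]-3-iodo-1-[(trimethylsilyl)oxy]propane | C[Si](C)(C)O[C@@H]([C@@H](O[Si](C)(C)C(C)(C)C)CI)c1ccc(OCc2ccccc2)c(OCc2ccccc2)c1 | intermediate (not isolated)
13 | (1R,2R)-1-[3,4-bis(benzyloxy)phenyl]-2-[(tert-butyldimethylsilyl)oxy]-3-iodopropan-1-ol | O[C@@H]([C@@H](O[Si](C)(C)C(C)(C)C)CI)c1ccc(OCc2ccccc2)c(OCc2ccccc2)c1 | intermediate
14 | benzyl-protected 8-bromo (4β→8) dimer, 3-O-(tert-butyldimethylsilyl) on the lower unit | c3ccccc3CO[C@@H]1[C@@H](c4c5O[C@H](c6ccc(OCc3ccccc3)c(OCc3ccccc3)c6)[C@@H](O[Si](C)(C)C(C)(C)C)Cc5c(OCc3ccccc3)cc4OCc3ccccc3)c2c(OCc3ccccc3)cc(OCc3ccccc3)c(Br)c2O[C@@H]1c8ccc(OCc3ccccc3)c(OCc3ccccc3)c8 | intermediate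
15 | benzyl-protected 8-bromo (4β→8) dimer, free 3-OH on the lower unit | c3ccccc3CO[C@@H]1[C@@H](c4c5O[C@H](c6ccc(OCc3ccccc3)c(OCc3ccccc3)c6)[C@@H](O)Cc5c(OCc3ccccc3)cc4OCc3ccccc3)c2c(OCc3ccccc3)cc(OCc3ccccc3)c(Br)c2O[C@@H]1c8ccc(OCc3ccccc3)c(OCc3ccccc3)c8 | intermediate
16 | 4-(benzyloxy)benzoyl chloride | O=C(Cl)c1ccc(OCc2ccccc2)cc1 | starting material
17 | benzyl-protected 8-bromo derivative of the target | c3ccccc3CO[C@@H]1[C@@H](c4c5O[C@H](c6ccc(OCc3ccccc3)c(OCc3ccccc3)c6)[C@@H](OC(=O)c7ccc(OCc3ccccc3)cc7)Cc5c(OCc3ccccc3)cc4OCc3ccccc3)c2c(OCc3ccccc3)cc(OCc3ccccc3)c(Br)c2O[C@@H]1c8ccc(OCc3ccccc3)c(OCc3ccccc3)c8 | intermediate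
18 | (2R,3S)-2-(3,4-dihydroxyphenyl)-8-[(2R,3R,4R)-2-(3,4-dihydroxyphenyl)-3,5,7-trihydroxychroman-4-yl]-5,7-dihydroxychroman-3-yl 4-hydroxybenzoate (CNP0288594.1) | O=C(O[C@H]1Cc2c(O)cc(O)c([C@H]3c4c(O)cc(O)cc4O[C@H](c4ccc(O)c(O)c4)[C@@H]3O)c2O[C@@H]1c1ccc(O)c(O)c1)c1ccc(O)cc1 | target

**Step count and risks**

Total steps: 12. Longest linear sequence: 8 steps (steps 1, 2, 3, 5, 9, 10, 11 and 12, from (−)-epicatechin).

Steps most likely to fail:

1. Step 9 (Proposed new method). The palladacycle at the crowded C4a position, which is flanked by the C5 benzyloxy group, may be alkylated too slowly by the β-branched iodide. The TBS group may migrate to the benzylic oxygen under base. The palladium alkoxide may undergo β-hydride elimination faster than C–O bond formation. The fallback uses known chemistry (directed ortho-lithiation, epoxide opening, intramolecular SNAr etherification), sets out from 4 and 10 and comes back at 15. 5-Fluororesorcinol is benzylated as in step 4 to 1,3-bis(benzyloxy)-5-fluorobenzene F1, and F1 is coupled with 4 as in step 5 to the fluoro analogue of 7, 8-bromo-4β-[2,4-bis(benzyloxy)-6-fluorophenyl]-3,5,7,3′,4′-penta-O-benzylepicatechin F2. Lithium 2,2,6,6-tetramethylpiperidide in THF at −78 °C should remove the proton between fluorine and the benzyloxy group. The aryllithium should then open the epoxide of 10 (added as its lithium alkoxide made with n-butyllithium, BF3·OEt2) at the CH2 terminus, which forms the C4–C4a bond in the diol 8-bromo-4β-{2,4-bis(benzyloxy)-5-[(2S,3R)-3-[3,4-bis(benzyloxy)phenyl]-2,3-dihydroxypropyl]-6-fluorophenyl}-3,5,7,3′,4′-penta-O-benzylepicatechin F3. KN(SiMe3)2 with 18-crown-6 in THF/DMF at 60–80 °C should then close ring C by displacement of fluoride by the benzylic alkoxide, which forms O1–C8a and gives 15. Closure by the C3 alkoxide would need a strained five-membered transition state and is not expected.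

2. Step 5. The iodoarene may be too weak a nucleophile, so that the cation decomposes before it is captured, or attack may occur between the two benzyloxy groups. The fallback sets out from 4 and 5 and comes back at 7. The free diphenol 5, a smaller and more reactive nucleophile, is used in excess with 4 (BF3·OEt2, THF/CH2Cl2, −20 °C) and should be alkylated para to one hydroxyl and ortho to iodine to give 8-bromo-4β-(2,4-dihydroxy-6-iodophenyl)-3,5,7,3′,4′-penta-O-benzylepicatechin F4. Benzylation of F4 (BnBr, K2CO3, DMF) gives 7.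

3. Step 8. The silyl iodide may ionise the electron-rich benzylic silyl ether or cleave benzyl ethers before the epoxide is consumed. The fallback avoids a silyl iodide, sets out from 10 and comes back at 13. 10 is protected as its triethylsilyl ether {(R)-[3,4-bis(benzyloxy)phenyl][(S)-oxiran-2-yl]methoxy}triethylsilane F5 (TESCl, imidazole, CH2Cl2). The epoxide is opened at CH2 with MgI2 (Et2O/toluene, −40 °C) to the iodohydrin (1R,2R)-1-[3,4-bis(benzyloxy)phenyl]-3-iodo-1-[(triethylsilyl)oxy]propan-2-ol F6. The new hydroxyl is silylated (TBSOTf, 2,6-lutidine, CH2Cl2, −78 °C) to (1R,2R)-1-[3,4-bis(benzyloxy)phenyl]-2-[(tert-butyldimethylsilyl)oxy]-3-iodo-1-[(triethylsilyl)oxy]propane F7. The more labile TES ether is then cleaved selectively (PPTS, MeOH, 0 °C) to give 13.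

**Further compounds**

F1 | step 9 | 1,3-bis(benzyloxy)-5-fluorobenzene | Fc1cc(OCc2ccccc2)cc(OCc2ccccc2)c1
F2 | step 9 | 8-bromo-4β-[2,4-bis(benzyloxy)-6-fluorophenyl]-3,5,7,3′,4′-penta-O-benzylepicatechin | c3ccccc3CO[C@@H]1[C@@H](c4c(F)cc(OCc3ccccc3)cc4OCc3ccccc3)c2c(OCc3ccccc3)cc(OCc3ccccc3)c(Br)c2O[C@@H]1c8ccc(OCc3ccccc3)c(OCc3ccccc3)c8
F3 | step 9 | 8-bromo-4β-{2,4-bis(benzyloxy)-5-[(2S,3R)-3-[3,4-bis(benzyloxy)phenyl]-2,3-dihydroxypropyl]-6-fluorophenyl}-3,5,7,3′,4′-penta-O-benzylepicatechin | c3ccccc3CO[C@@H]1[C@@H](c4c(F)c(C[C@H](O)[C@H](O)c6ccc(OCc3ccccc3)c(OCc3ccccc3)c6)c(OCc3ccccc3)cc4OCc3ccccc3)c2c(OCc3ccccc3)cc(OCc3ccccc3)c(Br)c2O[C@@H]1c8ccc(OCc3ccccc3)c(OCc3ccccc3)c8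
F4 | step 5 | 8-bromo-4β-(2,4-dihydroxy-6-iodophenyl)-3,5,7,3′,4′-penta-O-benzylepicatechin | c3ccccc3CO[C@@H]1[C@@H](c4c(I)cc(O)cc4O)c2c(OCc3ccccc3)cc(OCc3ccccc3)c(Br)c2O[C@@H]1c8ccc(OCc3ccccc3)c(OCc3ccccc3)c8
F5 | step 8 | {(R)-[3,4-bis(benzyloxy)phenyl][(S)-oxiran-2-yl]methoxy}triethylsilane | CC[Si](CC)(CC)O[C@@H]([C@@H]1CO1)c1ccc(OCc2ccccc2)c(OCc2ccccc2)c1
F6 | step 8 | (1R,2R)-1-[3,4-bis(benzyloxy)phenyl]-3-iodo-1-[(triethylsilyl)oxy]propan-2-ol | CC[Si](CC)(CC)O[C@@H]([C@@H](O)CI)c1ccc(OCc2ccccc2)c(OCc2ccccc2)c1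
F7 | step 8 | (1R,2R)-1-[3,4-bis(benzyloxy)phenyl]-2-[(tert-butyldimethylsilyl)oxy]-3-iodo-1-[(triethylsilyl)oxy]propane | CC[Si](CC)(CC)O[C@@H]([C@@H](O[Si](C)(C)C(C)(C)C)CI)c1ccc(OCc2ccccc2)c(OCc2ccccc2)c1
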